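**Retrosynthetic overview**
1. Target 20 ⇐ C3–CH2CO2H bond: axial addition of ketene bis(trimethylsilyl) acetal to the C3 peroxycarbenium ion from 3-methoxy-1,2-dioxane 18.
2. 18 ⇐ C6–ethyl bond: axial ethyl transfer from Et2Zn to the C6 peroxycarbenium ion of bis-peroxyketal 17 (new reaction; sets the quaternary centre).
3. 17 ⇐ cobalt-catalysed aerobic ring expansion of cyclobutanol 15 (O2 inserted into C1–C2): the 1,2-dioxane, the only ring of the target, is formed last, from the four-membered carbocycle.
4. 15 ⇐ alkenyllithium from iodide 6 + (3R)-cyclobutanone 13; the cyclobutane (first ring formed) comes from an auxiliary-controlled keteniminium/but-1-ene [2+2] that sets C4.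
5. 6 ⇐ hex-1-ene: Zr-catalysed asymmetric ethylalumination (side-chain centre), acetylide alkylation, Zr-catalysed methylalumination/iodination (E-alkene).

Assumption: the (2R,5R)-auxiliary is taken to give the (3R)-cyclobutanone in step 5; if the sense of induction is the opposite, the (2S,5S)-amine is used with no other change.
Convention: all 1,2-dioxanes are numbered as in the target (O1, O2, C3 bearing the acetic acid chain, C4, C5, C6).

**Step 1**
Reactants: 1 hex-1-ene
Product: 3 (3S)-3-(iodomethyl)heptane, via diethyl[(2S)-2-ethylhexyl]aluminium 2 (not isolated)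
Conditions: Et3Al (1.2 equiv), (+)-(NMI)2ZrCl2 (5 mol %; NMI = 1-neomenthylindenyl), CH2Cl2, 0 °C to rt; then I2 (3.5 equiv), THF, 0 °C
Reagents that add atoms: triethylaluminium CC[Al](CC)CC; iodine [I][I]
Why: Zirconium-catalysed asymmetric carboalumination (Negishi ethylalumination) adds Et–Al across the terminal alkene, the chiral zirconocene (antipode of the one that gives (R)-2-alkylalkanols) choosing the alkene face and so setting the (S) side-chain centre (about 90–95% ee expected), and iodinolysis of the C–Al bond gives the primary iodide.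

**Step 2**
Reactants: 3 (3S)-3-(iodomethyl)heptane
Product: 4 (4S)-4-ethyloct-1-yne
Conditions: LiC≡CH·H2NCH2CH2NH2 (1.5 equiv), DMSO, 0 °C to rt
Reagents that add atoms: lithium acetylide ethylenediamine complex [Li]C#C.NCCN
Why: SN2 alkylation of an acetylide at a primary iodide; the β-stereocentre is not involved.

**Step 3**
Reactants: 4 (4S)-4-ethyloct-1-yne
Product: 6 (1E,4S)-4-ethyl-1-iodo-2-methyloct-1-ene, via alkenyldimethylaluminium 5 (not isolated)
Conditions: Me3Al (2 equiv), Cp2ZrCl2 (25 mol %), CH2Cl2, 0 °C to rt; then I2 (1.2 equiv), THF, −30 to 0 °C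
Reagents that add atoms: trimethylaluminium C[Al](C)C; iodine [I][I]
Why: Negishi zirconium-catalysed methylalumination adds Me and Al syn across the terminal alkyne with Al on the terminal carbon, and iodinolysis of the alkenyl–Al bond with retention gives only the (E)-2-methylalkenyl iodide.

**Step 4**
Reactants: 7 methoxyacetyl chloride; 8 (2R,5R)-2,5-dimethylpyrrolidine
Product: 9 1-[(2R,5R)-2,5-dimethylpyrrolidin-1-yl]-2-methoxyethan-1-one
Conditions: aq. NaOH, CH2Cl2, 0 °C
Reagents that add atoms: none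
Why: Schotten–Baumann N-acylation of the C2-symmetric secondary amine, which attaches the chiral auxiliary.

**Step 5**
Reactants: 9 1-[(2R,5R)-2,5-dimethylpyrrolidin-1-yl]-2-methoxyethan-1-one; 10 but-1-ene
Product: 13 (3R)-3-ethyl-2-methoxycyclobutan-1-one, via keteniminium triflate 11 (not isolated), via cyclobutaniminium triflate 12 (not isolated)
Conditions: Tf2O (1.1 equiv), 2,4,6-collidine (1.2 equiv), CH2Cl2, −25 °C; but-1-ene (5 equiv), sealed tube, rt; then H2O, rt
Reagents that add atoms: water O
Why: Ghosez keteniminium–alkene [2+2] cycloaddition, in which the CH2 terminus of but-1-ene bonds to the central keteniminium carbon so that after iminium hydrolysis ethyl sits β and methoxy α to the carbonyl; the trans-2,5-dimethylpyrrolidine unit shields one alkene approach and sets C3 as (R) (ee to be measured; its C2 epimers are both used because C2 is erased in step 7).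

**Step 6**
Reactants: 6 (1E,4S)-4-ethyl-1-iodo-2-methyloct-1-ene; 13 (3R)-3-ethyl-2-methoxycyclobutan-1-one
Product: 15 (3R)-3-ethyl-1-[(1E,4S)-4-ethyl-2-methyloct-1-en-1-yl]-2-methoxycyclobutan-1-ol, via alkenyllithium 14 (not isolated)
Conditions: t-BuLi (2.0 equiv), Et2O, −78 °C; then 13, −78 °C; H2O quench
Reagents that add atoms: none
Why: Iodine–lithium exchange with retention of alkene geometry followed by 1,2-addition to the strained, highly electrophilic cyclobutanone; the diastereomers at C1 and C2 are carried on together because both centres lose their configuration in step 7.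

**Step 7**
Reactants: 15 (3R)-3-ethyl-1-[(1E,4S)-4-ethyl-2-methyloct-1-en-1-yl]-2-methoxycyclobutan-1-ol
Product: 17 (4R)-4-ethyl-6-[(1E,4S)-4-ethyl-2-methyloct-1-en-1-yl]-3,6-dimethoxy-1,2-dioxane, via dioxan-6-ol 16 (not isolated)
Conditions: Co(acac)2 (20 mol %), O2 (1 atm), 1,2-dichloroethane, 40 °C; then MeOH, PPTS (10 mol %), 3 Å molecular sieves, 0 °C to rt
Reagents that add atoms: dioxygen O=O; methanol CO
Why: Cobalt-catalysed aerobic oxidative ring expansion of a cyclobutanol, in which the alkoxy radical undergoes β-scission of C1–C2 towards the methoxy-stabilised radical, O2 is captured and the hydroperoxide closes onto the new enone carbonyl to give the 1,2-dioxan-6-ol, which acid-catalysed ketalisation converts to the bis-peroxyketal; C4 (old cyclobutane C3) is untouched and C3/C6 are left as anomeric mixtures on purpose.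

**Step 8**
Reactants: 17 (4R)-4-ethyl-6-[(1E,4S)-4-ethyl-2-methyloct-1-en-1-yl]-3,6-dimethoxy-1,2-dioxane
Product: 18 (4R,6R)-4,6-diethyl-6-[(1E,4S)-4-ethyl-2-methyloct-1-en-1-yl]-3-methoxy-1,2-dioxane
Conditions: Et2Zn (2 equiv), TMSOTf (1.1 equiv), CH2Cl2, −78 to −40 °C
Reagents that add atoms: diethylzinc CC[Zn]CC
Why: Proposed new method: TMSOTf ionises the far more labile tertiary allylic C6 peroxyketal (not the secondary C3 peroxyacetal) to a C6 peroxycarbenium ion and Et2Zn transfers an ethyl group to C6 along the axial trajectory of the half-chair that keeps the C4 ethyl pseudo-equatorial, so the new ethyl ends trans to the C4 ethyl and the alkenyl group equatorial and cis to it, which is (6R), while charge control and the fully substituted γ-carbon favour attack at C6 over the far alkene carbon; the closest known reaction types are Lewis acid-mediated allylsilane and silyl enol ether substitution of peroxyketals through peroxycarbenium ions and dialkylzinc or trialkylaluminium alkylation of cyclic oxocarbenium ions (axial, 1,3-trans attack), but alkyl transfer from an organozinc to a peroxycarbenium ion has not been shown.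

**Step 9**
Reactants: 18 (4R,6R)-4,6-diethyl-6-[(1E,4S)-4-ethyl-2-methyloct-1-en-1-yl]-3-methoxy-1,2-dioxane
Product: 20 2-[(3R,4R,6R)-4,6-diethyl-6-[(1E,4S)-4-ethyl-2-methyloct-1-en-1-yl]-1,2-dioxan-3-yl]acetic acid, via trimethylsilyl ester 19 (not isolated)
Conditions: CH2=C(OTMS)2 (2 equiv), TMSOTf (0.3 equiv), CH2Cl2, −78 °C; pH 5 aqueous work-up
Reagents that add atoms: 1,1-bis(trimethylsilyloxy)ethene C=C(O[Si](C)(C)C)O[Si](C)(C)C
Why: Mukaiyama-type addition of a silyl ketene acetal to a peroxycarbenium ion (known peroxyacetal substitution), where the C6 quaternary centre and the C4 ethyl lock the half-chair (alkenyl and C4 ethyl equatorial, C6 ethyl axial) and axial attack at C3 on the face opposite the axial C6 ethyl places the acetic acid chain cis to the C4 ethyl, which is (3R); the silyl ester is hydrolysed on work-up.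

**Compound list**
1 | hex-1-ene | C=CCCCC | starting material
2 | diethyl[(2S)-2-ethylhexyl]aluminium | CCCC[C@H](CC)C[Al](CC)CC | intermediate
3 | (3S)-3-(iodomethyl)heptane | CCCC[C@H](CC)CI | intermediate
4 | (4S)-4-ethyloct-1-yne | CCCC[C@H](CC)CC#C | intermediate
5 | [(1E,4S)-4-ethyl-2-methyloct-1-en-1-yl]dimethylaluminium | CCCC[C@H](CC)C/C(C)=C/[Al](C)C | intermediate
6 | (1E,4S)-4-ethyl-1-iodo-2-methyloct-1-ene | CCCC[C@H](CC)C/C(C)=C/I | intermediate
7 | methoxyacetyl chloride | COCC(=O)Cl | starting material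
8 | (2R,5R)-2,5-dimethylpyrrolidine | C[C@@H]1CC[C@@H](C)N1 | starting material
9 | 1-[(2R,5R)-2,5-dimethylpyrrolidin-1-yl]-2-methoxyethan-1-one | COCC(=O)N1[C@H](C)CC[C@H]1C | intermediate
10 | but-1-ene | C=CCC | starting material
11 | (2R,5R)-1-(2-methoxyethenylidene)-2,5-dimethylpyrrolidin-1-ium triflate (keteniminium triflate) | COC=C=[N+]1[C@H](C)CC[C@H]1C.[O-]S(=O)(=O)C(F)(F)F | intermediate
12 | (2R,5R)-1-[(3R)-3-ethyl-2-methoxycyclobutylidene]-2,5-dimethylpyrrolidin-1-ium triflate (cyclobutaniminium triflate) | CC[C@@H]1CC(=[N+]2[C@H](C)CC[C@H]2C)C1OC.[O-]S(=O)(=O)C(F)(F)F | intermediate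
13 | (3R)-3-ethyl-2-methoxycyclobutan-1-one (both C2 epimers) | O=C1C[C@@H](CC)C1OC | intermediate
14 | [(1E,4S)-4-ethyl-2-methyloct-1-en-1-yl]lithium | CCCC[C@H](CC)C/C(C)=C/[Li] | intermediate
15 | (3R)-3-ethyl-1-[(1E,4S)-4-ethyl-2-methyloct-1-en-1-yl]-2-methoxycyclobutan-1-ol (C1/C2 diastereomers) | CCCC[C@H](CC)C/C(C)=C/C1(O)C[C@@H](CC)C1OC | intermediate
16 | (4R)-4-ethyl-6-[(1E,4S)-4-ethyl-2-methyloct-1-en-1-yl]-3-methoxy-1,2-dioxan-6-ol (C3/C6 anomers) | CCCC[C@H](CC)C/C(C)=C/C1(O)C[C@@H](CC)C(OC)OO1 | intermediate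
17 | (4R)-4-ethyl-6-[(1E,4S)-4-ethyl-2-methyloct-1-en-1-yl]-3,6-dimethoxy-1,2-dioxane (C3/C6 anomers) | CCCC[C@H](CC)C/C(C)=C/C1(OC)C[C@@H](CC)C(OC)OO1 | intermediate
18 | (4R,6R)-4,6-diethyl-6-[(1E,4S)-4-ethyl-2-methyloct-1-en-1-yl]-3-methoxy-1,2-dioxane (C3 anomers) | CCCC[C@H](CC)C/C(C)=C/[C@@]1(CC)C[C@@H](CC)C(OC)OO1 | intermediate
19 | trimethylsilyl 2-[(3R,4R,6R)-4,6-diethyl-6-[(1E,4S)-4-ethyl-2-methyloct-1-en-1-yl]-1,2-dioxan-3-yl]acetate | CCCC[C@H](CC)C/C(C)=C/[C@@]1(CC)C[C@@H](CC)[C@@H](CC(=O)O[Si](C)(C)C)OO1 | intermediate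
20 | 2-[(3R,4R,6R)-4,6-diethyl-6-[(1E,4S)-4-ethyl-2-methyloct-1-en-1-yl]-1,2-dioxan-3-yl]acetic acid | CCCC[C@H](CC)C/C(C)=C/[C@@]1(CC)C[C@@H](CC)[C@@H](CC(=O)O)OO1 | target

**Totals**
Total step count: 9. Longest linear sequence: 7 steps (1, 2, 3, 6, 7, 8, 9).

**Three steps most likely to fail**

Step 5 (α-methoxy keteniminium [2+2]; level and sense of asymmetric induction uncertain). The fallback sets out from 10 and comes back at 13; it replaces auxiliary control by desymmetrisation of an achiral cyclobutanone. Dichloroketene (Cl3CCOCl, Zn dust, Et2O) adds to 10 to give racemic 2,2-dichloro-3-ethylcyclobutan-1-one F1. Zn/AcOH dechlorination gives achiral 3-ethylcyclobutan-1-one F2. Enantiotopic α-deprotonation with C2-symmetric lithium bis(1-phenylethyl)amide (whichever enantiomer gives the 3R series) and internal TMSCl quench at −100 °C gives (3R)-3-ethyl-1-(trimethylsilyloxy)cyclobut-1-ene F3. Rubottom oxidation (mCPBA, then dilute acid) gives (3R)-3-ethyl-2-hydroxycyclobutan-1-one F4. O-Methylation (MeI, Ag2O) gives 13.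

Step 7 (aerobic ring expansion on a tertiary allylic, α-methoxy cyclobutanol). The fallback sets out from 15 and comes back at 17; it separates C–C cleavage from peroxide installation. (NH4)2Ce(NO3)6 in MeOH opens 15 by alkoxy-radical β-scission; the methoxy-stabilised radical is oxidised and trapped by MeOH, giving (2R,5E,8S)-2,8-diethyl-1,1-dimethoxy-6-methyldodec-5-en-4-one F5. Ethereal H2O2 (1.5 equiv) with PPTS in MeOH then effects acid-catalysed peroxyacetal exchange and peroxyketalisation of the 1,4-keto acetal to 17.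

Step 8 (the proposed new ethylation; risks are hydride transfer, attack at the far alkene carbon, O–O cleavage and loss of face selectivity). The fallback uses known chemistry only, sets out from 13 and 6 and comes back at 18, but it is not selective at C6. EtMgBr adds to 13 to give (3R)-1,3-diethyl-2-methoxycyclobutan-1-ol F6. (NH4)2Ce(NO3)6 in MeOH opens F6 to (5R)-5-ethyl-6,6-dimethoxyhexan-3-one F7. Alkenyllithium 14 (from 6, t-BuLi) adds to F7 to give the tertiary allylic alcohol (2R,5E,8S)-2,4,8-triethyl-1,1-dimethoxy-6-methyldodec-5-en-4-ol F8 as both C4 epimers. Ethereal H2O2 with catalytic camphorsulfonic acid converts the tertiary allylic alcohol to the hydroperoxide by SN1 substitution and closes it onto the acetal carbon. This gives 18 together with its C6 epimer (4R,6S)-4,6-diethyl-6-[(1E,4S)-4-ethyl-2-methyloct-1-en-1-yl]-3-methoxy-1,2-dioxane F9, which is removed by chromatography; 18 then continues with step 9.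

**Further compounds**
F1 | step 5 | 2,2-dichloro-3-ethylcyclobutan-1-one (racemic) | CCC1CC(=O)C1(Cl)Cl
F2 | step 5 | 3-ethylcyclobutan-1-one | CCC1CC(=O)C1
F3 | step 5 | (3R)-3-ethyl-1-(trimethylsilyloxy)cyclobut-1-ene | C[Si](C)(C)OC1=C[C@H](CC)C1
F4 | step 5 | (3R)-3-ethyl-2-hydroxycyclobutan-1-one | O=C1C[C@@H](CC)C1O
F5 | step 7 | (2R,5E,8S)-2,8-diethyl-1,1-dimethoxy-6-methyldodec-5-en-4-one | CCCC[C@H](CC)C/C(C)=C/C(=O)C[C@@H](CC)C(OC)OC
F6 | step 8 | (3R)-1,3-diethyl-2-methoxycyclobutan-1-ol | CCC1(O)C[C@@H](CC)C1OC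
F7 | step 8 | (5R)-5-ethyl-6,6-dimethoxyhexan-3-one | CCC(=O)C[C@@H](CC)C(OC)OC
F8 | step 8 | (2R,5E,8S)-2,4,8-triethyl-1,1-dimethoxy-6-methyldodec-5-en-4-ol | CCCC[C@H](CC)C/C(C)=C/C(O)(CC)C[C@@H](CC)C(OC)OC
F9 | step 8 | (4R,6S)-4,6-diethyl-6-[(1E,4S)-4-ethyl-2-methyloct-1-en-1-yl]-3-methoxy-1,2-dioxane | CCCC[C@H](CC)C/C(C)=C/[C@]1(CC)C[C@@H](CC)C(OC)OO1
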